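The runs come from a simulation from invented constants.

Product cannot stand below zero, yet the straight line through the last two zeta readings lies 2.7 percentage points below zero at 2.50 min. One line therefore cannot describe the run, so I solved its two ends apart and joined them.

| flask | substrate | solid reagent | free catalyst | second catalyst | remark | time |
|---|---|---|---|---|---|---|
| zeta | 0.37 M (fed, over 12 min) | 1.2 equiv | 0.08 mol% | 0.76 mol% | run made earlier; the fed solution adds 0.25 times the starting volume |  |
| eta | 0.37 M (fed, over 12 min) | 1.2 equiv | 0.18 mol% | 0.76 mol% | run made earlier; the fed solution adds 0.25 times the starting volume |  |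
| flask | 0.37 M (fed, over 12 min) | 1.20 equiv | 0.12 mol% | 0.76 mol% | the fed solution adds 0.25 times the starting volume | 30 min |

| run | time / min | product / % |
|---|---|---|
| zeta | 2.50 | 0 |
| zeta | 4.00 | 0 |
| zeta | 6.00 | 0 |
| zeta | 10.0 | 0 |
| zeta | 20.0 | 2.9 |
| zeta | 30.0 | 6.1 |
| eta | 2.50 | 0.6 |
| eta | 4.00 | 0.1 |
| eta | 6.00 | 0.3 |
| eta | 10.0 | 0.6 |
| eta | 20.0 | 3.8 |
| eta | 30.0 | 7.2 |

(scatter of a reading: 0.5 percentage points)

- amounts are per litre of the starting volume; all of the dose is in the solution fed
- solid reagent is a solid; its amount is given per volume of the solution
- at the start none of the solid reagent is in solution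
- percentages count the whole charge, also what has not yet gone in

1. amount of product in percent of the substrate charged, at 3.0 min, 10 min, 20 min and 30 min

At the early end, every reading up to 10.0 min in both runs stood at or below 0.6 %. At the late end I used the late gain, the percentage points of product added from 20.0 min to 30.0 min. Zeta gave 3.2 points and eta 3.4 points.

These two numbers looked contradictory, because eta carried more free catalyst than zeta, 2.25 times as much. But a late gain is the difference of two readings, so its scatter is 0.71 points, and the gap of 0.2 points is smaller than that. The readings could not tell the two gains apart, so I carried their mean, the late gain of 3.3 points.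

The apparent onset (the induction period), where the late line meets zero, read 10.9 min for zeta and 8.82 min for eta. The flask's loading lies 40.0 % of the way from zeta to eta, which put its onset at 10.1 min. My line for the flask therefore stayed at zero through 10 min, then reached 3.27 % at 20 min and 6.57 % at 30 min.

The forecast gave 0.1 %, 0.3 %, 3.3 % and 6.5 %, on the ground that “More free catalyst therefore seems to shorten the lag slightly, while barely changing the later rate”. It stood a little below mine at 30 min.

The flask gave 0.0105 %, 0.442 %, 2.73 % and 6.60 %, so the forecast held.

    second catalyst + open intermediate ⇌ catalyst intermediate (K = 0.769 M⁻¹, k = 0.575 M⁻¹ s⁻¹)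
    coupling partner + catalyst intermediate → second catalyst + product (k = 3.53 M⁻¹ s⁻¹)
    substrate + free catalyst → free catalyst + open intermediate (k = 3.86 M⁻¹ s⁻¹)
    coupling partner ⇌ dormant form (K = 7.88, k = 0.00684 s⁻¹)
    solid reagent ⇌ coupling partner, rate k5*(cs5 - [coupling partner]) while solid is left; crystals form when [coupling partner] > cs5 (solubility = 0.220 M, k = 4.26 × 10⁻⁴ s⁻¹)
    coupling partner + second catalyst ⇌ idle complex, settled at all times (K = 6.70 M⁻¹)

At 30.0 min the flask held 79.2 % open intermediate against 6.60 % product. Its own late gain was 3.9 points, which is 0.60 points above the carried value, a gap larger than the scatter of 0.5 points on that mean of two gains.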